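**Plan**

1. Retrosynthesis: both dihydropyran rings are cut by retro-hetero-Diels–Alder, ring B (O–C2 and CH2–C1) first and ring A (O–C9 and CH2–C8) second. This leaves two molecules of one tropolone o-quinone methide and (S)-10-hydroxyhumulene.
2. Enabling feature: each dihydropyran is the four-atom unit O–C=C–CH2 of a tropolone laid across a former E-trisubstituted alkene of the 11-membered humulene ring, with the ether oxygen on the methyl-bearing carbon. The C10 carbinol is allylic to the C8=C9 alkene under ring A.
3. Fragment 1: 2,5-dimethylresorcinol is formylated, the benzene ring is expanded to the tropolone by a two-enzyme dearomatisation and ring expansion, and the aldehyde is reduced to the hydroxymethyl tropolone (the quinone methide at the alcohol oxidation level, nothing to remove later).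
4. Fragment 2: α-humulene is hydroxylated at C10, oxidised to the enone and reduced (Corey–Bakshi–Shibata) to the (S)-alcohol.
5. Both rings arise in one pot in step 7: ring A first, closed by a hetero-Diels–Alderase at the allylic-alcohol alkene C8=C9, then ring B at the remaining trisubstituted alkene C1=C2 with a second molecule of the same quinone methide.
6. Stereochemistry: C10 from the CBS reduction; C8/C9 and C1/C2 from suprafacial addition to E-alkenes (trans fusions), the face chosen by the enzyme for ring A and by the ring conformation for ring B.

Key step: step 7

Numbering: humulene numbering is used throughout, C1H=C2(CH3)–C3H2–C4H=C5H–C6(CH3)2–C7H2–C8H=C9(CH3)–C10H2–C11H2; the target is (1R,2R,8R,9R,10S).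

Assumption: the pathway hetero-Diels–Alderase is taken to convert (S)-10-hydroxyhumulene into the ring A configuration of the target and to let the mono-adduct go on to the bis-adduct in the same pot, and quinol 4 is written as its (R) form, a centre that is lost within the same step.

**Route**

Step 1
Reactants: 1 2,5-dimethylbenzene-1,3-diol
Product: 3 2,4-dihydroxy-3,6-dimethylbenzaldehyde (3-methylorcinaldehyde), via iminium chloride 2 (not isolated)
Conditions: POCl3, DMF, MeCN, 0 °C to rt; then H2O, 50 °C
Reagents that add atoms: N,N-dimethylformamide, CN(C)C=O (formyl carbon); water, O (aldehyde oxygen)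
Why: Vilsmeier–Haack formylation; the two open ring positions of the symmetrical resorcinol are equivalent, each ortho to one hydroxyl and para to the other, so only one aldehyde can form.

Step 2
Reactants: 3 3-methylorcinaldehyde
Product: 5 stipitaldehyde (5-formyl-2,4-dihydroxy-6-methylcyclohepta-2,4,6-trien-1-one), via o-quinol 4 (not isolated)
Conditions: flavin-dependent monooxygenase (TropB type), NADP+ (cat.), Na2HPO3, phosphite dehydrogenase, air, KH2PO4/K2HPO4 buffer pH 8.0, 30 °C; then α-ketoglutarate-dependent non-heme iron dioxygenase (TropC type), 2-oxoglutaric acid, FeSO4 (cat.), ascorbic acid (cat.), air, 30 °C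
Reagents that add atoms: dioxygen, O=O
Why: This is the native fungal tropolone sequence on its native substrate: flavin-dependent hydroxylative dearomatisation at the methyl-bearing C3 gives the o-quinol, and the iron enzyme abstracts hydrogen from that methyl group so that its carbon is inserted between C2 and C3 (radical ring expansion of the six- to the seven-membered ring), the quinol stereocentre being lost on aromatisation.

Step 3
Reactants: 5 stipitaldehyde
Product: 6 2,4-dihydroxy-5-(hydroxymethyl)-6-methylcyclohepta-2,4,6-trien-1-one (tropolone alcohol)
Conditions: NaBH4, MeOH, 0 °C; aqueous work-up at pH 4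
Reagents that add atoms: none
Why: Borohydride reduction of the aryl aldehyde; the tropolone carbonyl is masked as its tropolonate under the basic conditions and the low temperature should keep the product from losing water to the quinone methide.

Step 4
Reactants: 7 α-humulene
Product: 8 racemic 10-hydroxyhumulene, (2E,6E,9E)-2,5,5,9-tetramethylcycloundeca-2,6,9-trien-1-ol
Conditions: SeO2 (20 mol %), t-BuOOH (2 equiv), CH2Cl2, 0 °C to rt
Reagents that add atoms: selenium dioxide, O=[Se]=O (delivers the oxygen); tert-butyl hydroperoxide, CC(C)(C)OO (reoxidant and ultimate oxygen source)
Why: Riley allylic oxidation (ene reaction then [2,3]-sigmatropic shift), which hydroxylates the ring CH2 at the more substituted end of a trisubstituted alkene and returns the E double bond; C10 is the only such CH2 that is not doubly allylic, and the alcohol forms as the racemate.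

Step 5
Reactants: 8 racemic 10-hydroxyhumulene
Product: 9 (2E,6E,9E)-2,5,5,9-tetramethylcycloundeca-2,6,9-trien-1-one (humulen-10-one)
Conditions: MnO2 (activated, excess), CH2Cl2, rt
Reagents that add atoms: none
Why: Allylic alcohol oxidation with MnO2 under neutral conditions, which spare the three alkenes and avoid base that could move the C1=C2 alkene into conjugation through C11.

Step 6
Reactants: 9 humulen-10-one
Product: 10 (S)-10-hydroxyhumulene, (1S,2E,6E,9E)-2,5,5,9-tetramethylcycloundeca-2,6,9-trien-1-ol
Conditions: (R)-2-methyl-CBS-oxazaborolidine (20 mol %), catecholborane (1.5 equiv), toluene, −78 °C; then H2O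
Reagents that add atoms: none
Why: Corey–Bakshi–Shibata reduction: the α-methyl alkenyl arm acts as the large group and the ring CH2 as the small one, so the (R)-catalyst should deliver hydride to the face that gives the (S)-carbinol at C10, and catecholborane at −78 °C leaves the alkenes untouched.

Step 7
Reactants: 10 (S)-10-hydroxyhumulene; 6 tropolone alcohol (two molecules are incorporated)
Product: 13 CNP0283947.4 (1R,2R,8R,9R,10S), via o-quinone methide 11 (not isolated), via ring A mono-adduct 12 (not isolated)
Conditions: recombinant hetero-Diels–Alderase of the tropolone sesquiterpenoid pathway (about 2 mol %), KH2PO4/K2HPO4 buffer (50 mM, pH 7.5), DMSO (5 % v/v), 30 °C; 6 (3.5 equiv in all) added in portions, the first 1.2 equiv until 10 is consumed, the remainder until 12 is consumed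
Reagents that add atoms: none
Why: The enzyme assists loss of water from 6 to give o-quinone methide 11, whose 1-oxadiene (tropolone O=C–C=CH2) adds across the C8=C9 alkene of 10 in a concerted but asynchronous inverse-electron-demand hetero-Diels–Alder reaction, the CH2–C8 bond leading and the O–C9 bond following, to give mono-adduct 12; a second molecule of 11 then adds in the same way across C1=C2 of 12 (CH2 to C1, O to C2). The closest known reaction type is the hetero-Diels–Alderase-catalysed cycloaddition of this quinone methide with humulenol in the biosynthesis of the tropolone sesquiterpenoids, together with the uncatalysed thermal cycloaddition of o-quinone methides with the trisubstituted alkenes of humulene. Ring A and ring B, both dihydropyrans, are each closed by an intermolecular [4+2] cycloaddition that forms the C–C and the C–O bond of the ring through a six-membered transition state. C8 and C9 are set relative to each other by suprafacial addition to the E-alkene (H on C8 trans to CH3 on C9) and in the absolute sense by the alkene face that the active site exposes once the C10 hydroxyl of the (S)-alcohol is bound; C1 and C2 are likewise set trans by suprafacial addition to the E-alkene, and their face by approach from the outside of the ring in the conformer fixed by ring A and the C10 carbinol, or by the active site if the enzyme also turns over 12. The step needs site selectivity for C8=C9 in the first event and for C1=C2 over the disubstituted C4=C5 in the second, the regiochemistry CH2 to the CH carbon and O to the methyl-bearing carbon, and one alkene face each time; the enzyme pocket with the allylic C10 hydroxyl as recognition handle secures the first site and face, the higher nucleophilicity of a trisubstituted over a 1,2-disubstituted alkene secures the second site, and the polarisation of each trisubstituted alkene (cationic character best borne at the tertiary carbon) secures the regiochemistry. Water in the medium only returns stray 11 to 6, so the quinone methide is not lost while it waits for the slower second cycloaddition.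

**Compound list**

1 | 2,5-dimethylbenzene-1,3-diol | Cc1cc(O)c(C)c(O)c1 | starting material
2 | N-[(2,4-dihydroxy-3,6-dimethylphenyl)methylidene]-N-methylmethanaminium chloride | C[N+](C)=Cc1c(C)cc(O)c(C)c1O.[Cl-] | intermediate
3 | 2,4-dihydroxy-3,6-dimethylbenzaldehyde (3-methylorcinaldehyde) | Cc1cc(O)c(C)c(O)c1C=O | intermediate
4 | (R)-2,3-dihydroxy-3,6-dimethyl-4-oxocyclohexa-1,5-diene-1-carbaldehyde (o-quinol) | CC1=CC(=O)[C@](C)(O)C(O)=C1C=O | intermediate
5 | stipitaldehyde, 5-formyl-2,4-dihydroxy-6-methylcyclohepta-2,4,6-trien-1-one | Cc1cc(=O)c(O)cc(O)c1C=O | intermediate
6 | 2,4-dihydroxy-5-(hydroxymethyl)-6-methylcyclohepta-2,4,6-trien-1-one (tropolone alcohol) | Cc1cc(=O)c(O)cc(O)c1CO | intermediate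
7 | α-humulene, (1E,4E,8E)-2,6,6,9-tetramethylcycloundeca-1,4,8-triene | C/C1=C\CC(C)(C)/C=C/C/C(C)=C/CC1 | starting material
8 | racemic 10-hydroxyhumulene, (2E,6E,9E)-2,5,5,9-tetramethylcycloundeca-2,6,9-trien-1-ol | C/C1=C\CC(C)(C)/C=C/C/C(C)=C/CC1O | intermediate
9 | humulen-10-one, (2E,6E,9E)-2,5,5,9-tetramethylcycloundeca-2,6,9-trien-1-one | C/C1=C\CC(C)(C)/C=C/C/C(C)=C/CC1=O | intermediate
10 | (S)-10-hydroxyhumulene, (1S,2E,6E,9E)-2,5,5,9-tetramethylcycloundeca-2,6,9-trien-1-ol | C/C1=C\CC(C)(C)/C=C/C/C(C)=C/C[C@@H]1O | intermediate
11 | tropolone o-quinone methide, 2-hydroxy-6-methyl-5-methylidenecyclohepta-2,6-diene-1,4-dione | C=C1C(=O)C=C(O)C(=O)C=C1C | intermediate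
12 | ring A mono-adduct: (S)-10-hydroxyhumulene with one tropolone-fused dihydropyran across C8–C9 (aryl CH2 on C8, aryl O on C9, H on C8 trans to CH3 on C9; 8R,9R,10S); C1=C2 and C4=C5 remain E | Cc1cc(=O)c(O)cc2c1C[C@H]1CC(C)(C)/C=C/C/C(C)=C/C[C@H](O)[C@]1(C)O2 | intermediate
13 | CNP0283947.4: 10-hydroxyhumulene carrying tropolone-fused dihydropyrans across C8–C9 (ring A) and C1–C2 (ring B), both trans-fused, C4=C5 E; 1R,2R,8R,9R,10S | Cc1cc(=O)c(O)cc2c1C[C@H]1CC(C)(C)/C=C/C[C@@]3(C)Oc4cc(O)c(=O)cc(C)c4C[C@@H]3C[C@H](O)[C@]1(C)O2 | target

**Summary**

Total step count: 7. Longest linear sequence: 4 steps (7 to 13 through steps 4 to 7; equally 1 to 13 through steps 1 to 3 and 7).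

Steps most likely to fail:

Step 7. The enzyme may express poorly, turn over slowly on preparative scale, discriminate insufficiently between the two trisubstituted alkenes, or stop at the mono-adduct. If only the second cycloaddition fails in buffer, 12 is extracted and heated with 6 in o-xylene at 150 °C.

Step 4. The selenium reagent may attack the more nucleophilic C1=C2 alkene (at its methyl group or the doubly allylic C3) instead of the C8=C9 region, or over-oxidise. Fallback, from 7 back to 8: 7 is first treated with mCPBA (1 equiv, CH2Cl2, 0 °C), which epoxidises the most nucleophilic alkene C1=C2, to give racemic humulene 1,2-epoxide F1. SeO2/t-BuOOH then finds only one trisubstituted alkene and should hydroxylate C10 to give the 10-hydroxy epoxide F2 as a pair of carbinol epimers. Stereospecific deoxygenation with Ph3P=Se and CF3CO2H in CH2Cl2 (retention of the E geometry) returns to racemic alcohol 8, the alkene having been protected as its epoxide during the oxidation.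

Step 6. Poor facial discrimination by the oxazaborolidine may leave the alcohol with low enantiomeric purity, because the two arms of the eleven-membered ketone differ less in size than those of an acyclic enone. Fallback, from 8 to 10, bypassing 9: racemic 8 is resolved by lipase-catalysed transesterification (immobilised Candida antarctica lipase B, vinyl acetate, hexane, 30 °C). By the usual empirical preference of this lipase, the (R)-alcohol should be acylated to (R)-10-acetoxyhumulene F3. The (S)-alcohol 10 should remain unreacted and is separated from F3 by chromatography.

**Further compounds**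

F1 | step 4 | racemic humulene 1,2-epoxide (trans epoxide, one enantiomer drawn) | C/C1=C\CC(C)(C)/C=C/C[C@@]2(C)O[C@@H]2CC1
F2 | step 4 | racemic 10-hydroxyhumulene 1,2-epoxide (trans epoxide, both C10 epimers) | C/C1=C\CC(C)(C)/C=C/C[C@@]2(C)O[C@@H]2CC1O
F3 | step 6 | (R)-10-acetoxyhumulene, (1R,2E,6E,9E)-2,5,5,9-tetramethylcycloundeca-2,6,9-trien-1-yl acetate | C/C1=C\CC(C)(C)/C=C/C/C(C)=C/C[C@H]1OC(C)=O
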